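**Retrosynthetic overview**
- The decalin with its C5, C6, C9 and C10 stereocentres and the 8-methylene is taken from (+)-larixol. The 4α-CH2OH is made by 6α-OH-directed δ-C–H silylation and oxidation, with the 8-methylene masked as an epoxide and the C13 ketone as a ketal.
- Side chain: C13=C14 by Horner–Wadsworth–Emmons olefination of the C13 methyl ketone; C15–C5′ by an Evans chloroacetate syn-aldol on the C15 enal, which leads to a cis-15,5′-epoxy methyl ketone.
- Key disconnection: furanone C3′=C4′ and O1′–C5′ are made together in a (3+2)-type annulation. The cis-α,β-epoxy methyl ketone supplies C4′ (ketone carbon) and C5′ (epoxide carbon); a phosphonoacetate supplies C3′ and the carboxylate O1′. Z-selective olefination is followed by 5-exo epoxide opening with inversion, which also frees 15-OH.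
- Enabling feature: the furanone O1′–C5′ bond is vicinal and syn to the free C15–OH, and furanone C4′ carries a methyl. C15–O/C5′ is therefore a latent cis-epoxide and C4′ a latent methyl ketone, and the lactone carboxylate reaches C5′ through a five-membered ring.
- Ring order: decalin (from larixol), then the oxirane (step 13), then the furanone last (step 16, together with the final desilylation).

Key step: step 16

Remark: (+)-larixol, (13S)-labda-8(17),14-diene-6α,13-diol, is assumed to be a purchasable chiral-pool starting material; labdane numbers are used for C1–C15 (C18 = 4α-carbon, C17 = exocyclic methylene), and the furanone is numbered O1′, C2′(=O), C3′, C4′(CH3), C5′ (bonded to C15).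

Step 1
Reactants: 1 (+)-larixol
Product: 2 6α-hydroxy-14,15-dinorlabd-8(17)-en-13-one
Conditions: KMnO4, MgSO4, acetone, 0 °C → rt
Reagents that add atoms: none
Why: Permanganate degrades the accessible vinyl carbinol (dihydroxylation, glycol cleavage, oxidative decarboxylation) to the C13 methyl ketone, while the hindered 8(17)-methylene and the secondary 6α-OH should survive, as in the known degradation of manool-type labdanes.

Step 2
Reactants: 2 6α-hydroxy-14,15-dinorlabd-8(17)-en-13-one
Product: 3 13,13-ethylenedioxy-14,15-dinorlabd-8(17)-en-6α-ol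
Conditions: HOCH2CH2OH, PPTS, benzene, reflux (Dean–Stark)
Reagents that add atoms: ethylene glycol OCCO
Why: Acid-catalysed ketalisation of the unhindered methyl ketone masks the carbonyl against the Si–H chemistry of step 4; the weak acid should not move the exocyclic alkene.

Step 3
Reactants: 3 13,13-ethylenedioxy-14,15-dinorlabd-8(17)-en-6α-ol
Product: 4 8α,17-epoxy-13,13-ethylenedioxy-14,15-dinorlabdan-6α-ol
Conditions: mCPBA, NaHCO3, CH2Cl2, 0 °C
Reagents that add atoms: mCPBA OOC(=O)c1cccc(Cl)c1
Why: Prilezhaev epoxidation of the only alkene, from the face anti to the axial 10-methyl, masks the 1,1-disubstituted alkene that would otherwise be hydrosilylated in step 4; either C8 epimer converges in step 6.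

Step 4
Reactants: 4 8α,17-epoxy-13,13-ethylenedioxy-14,15-dinorlabdan-6α-ol
Product: 6 6α-O,18-C-diethylsilylene-bridged oxasilinane of 4, via diethylhydrosilyl ether 5 (not isolated)
Conditions: (i) Et2SiH2, [Ir(cod)OMe]2 (cat.), THF, rt; (ii) [Rh(cod)Cl]2 (cat.), Xantphos, norbornene, THF, 100 °C
Reagents that add atoms: diethylsilane CC[SiH2]CC
Why: Dehydrogenative O-silylation followed by alcohol-directed, δ-selective dehydrogenative C(sp3)–H silylation of a primary C–H closes a six-membered oxasilacycle; the equatorial 6α-oxygen is peri-syn to the equatorial 4α-methyl while the 4β- and 10β-methyls lie on the other face, so C4 becomes a stereocentre with 4α-CH2Si and 4β-CH3.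

Step 5
Reactants: 6 oxasilinane
Product: 7 8α,17-epoxy-13,13-ethylenedioxy-14,15-dinorlabdane-6α,18-diol
Conditions: H2O2 (aq.), KHCO3, KF, THF/MeOH, 50 °C
Reagents that add atoms: hydrogen peroxide OO
Why: Tamao–Fleming oxidation turns the C18–Si bond into C18–OH with retention and releases 6-OH; the epoxide and ketal should tolerate buffered basic peroxide.

Step 6
Reactants: 7 8α,17-epoxy-13,13-ethylenedioxy-14,15-dinorlabdane-6α,18-diol
Product: 10 6α,18-dihydroxy-14,15-dinorlabd-8(17)-en-13-one, via iodohydrin 8 (not isolated), via alkene ketal diol 9 (not isolated)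
Conditions: NaI, Zn, NaOAc, AcOH, rt; then H2O, 45 °C
Reagents that add atoms: water O
Why: Iodide opening of the epoxide and zinc-induced β-elimination of the iodohydrin regenerate the 8(17)-alkene regiospecifically (the only possible elimination), after which aqueous acetic acid hydrolyses the dioxolane without isomerising the alkene.

Step 7
Reactants: 10 6α,18-dihydroxy-14,15-dinorlabd-8(17)-en-13-one
Product: 11 6α,18-bis(triethylsilyloxy)-14,15-dinorlabd-8(17)-en-13-one
Conditions: Et3SiCl, imidazole, DMAP (cat.), DMF, rt → 40 °C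
Reagents that add atoms: chlorotriethylsilane CC[Si](Cl)(CC)CC
Why: Standard silylation of both hydroxyls; the triethylsilyl ethers should survive the basic and organometallic steps and fall to fluoride in step 16.

Step 8
Reactants: 11 6α,18-bis(triethylsilyloxy)-14,15-dinorlabd-8(17)-en-13-one
Product: 12 (13E)-N-methoxy-N-methyl-6α,18-bis(triethylsilyloxy)labda-8(17),13-dien-15-amide
Conditions: (EtO)2P(O)CH2C(O)N(OMe)Me, NaH, THF, 0 °C → reflux
Reagents that add atoms: diethyl {2-[methoxy(methyl)amino]-2-oxoethyl}phosphonate CCOP(=O)(CC(=O)N(C)OC)OCC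
Why: Horner–Wadsworth–Emmons olefination of the methyl ketone under reversible addition should place the amide trans to the larger C12 chain (13E); the minor 13Z isomer is to be removed by chromatography.

Step 9
Reactants: 12 (13E)-Weinreb enamide
Product: 13 (13E)-6α,18-bis(triethylsilyloxy)labda-8(17),13-dien-15-al
Conditions: i-Bu2AlH, THF, −78 °C; aq. KNaC4H4O6
Reagents that add atoms: none
Why: Hydride addition to the Weinreb amide gives a chelated hemiaminal that releases the enal only on work-up, so over-reduction and 1,4-reduction should not occur.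

Step 10
Reactants: 14 (R)-4-benzyloxazolidin-2-one; 15 chloroacetyl chloride
Product: 16 (R)-4-benzyl-3-(chloroacetyl)oxazolidin-2-one
Conditions: n-BuLi, THF, −78 °C; then 15, −78 → 0 °C
Reagents that add atoms: none
Why: N-acylation of the lithiated oxazolidinone with the acid chloride.

Step 11
Reactants: 13 (13E)-enal; 16 (R)-4-benzyl-3-(chloroacetyl)oxazolidin-2-one
Product: 17 syn-chlorohydrin imide (13 extended at C15 by C15H(OH)–C5′H(Cl)–C(=O)–N-oxazolidinone; 15S,5′R)
Conditions: 16, n-Bu2BOSO2CF3, Et3N, CH2Cl2, −78 → 0 °C; then 13, −78 → 0 °C; pH 7 buffer, MeOH, H2O2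
Reagents that add atoms: none
Why: Evans syn-aldol reaction: the Z-boron enolate reacts through a Zimmerman–Traxler transition state on the face away from the benzyl group, which sets C15 (S) and C5′ (R) as the syn-chlorohydrin; the enal should react 1,2.

Step 12
Reactants: 17 syn-chlorohydrin imide
Product: 18 syn-chlorohydrin Weinreb amide (15S,5′R)
Conditions: Me3Al, MeONHMe·HCl, CH2Cl2, −20 → 0 °C
Reagents that add atoms: N,O-dimethylhydroxylamine hydrochloride CNOC.Cl
Why: Aluminium amide transamidation of the exocyclic imide carbonyl, assisted by the β-hydroxyl, releases the auxiliary without touching C15 or C5′.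

Step 13
Reactants: 18 syn-chlorohydrin Weinreb amide
Product: 19 cis-15,5′-epoxy Weinreb amide (15S,5′S)
Conditions: K2CO3, MeOH, 0 °C
Reagents that add atoms: none
Why: Intramolecular Williamson closure (second stage of a Darzens reaction): the C15 alkoxide displaces chloride with inversion at C5′, so the syn-chlorohydrin gives the cis-epoxide stereospecifically.

Step 14
Reactants: 19 cis-15,5′-epoxy Weinreb amide
Product: 20 cis-15,5′-epoxy methyl ketone (15S,5′S; the ketone carbon is the future C4′)
Conditions: MeLi, THF, −78 °C; pH 7 buffer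
Reagents that add atoms: methyllithium [Li]C
Why: Weinreb ketone synthesis: the chelated tetrahedral adduct prevents over-addition, and the epoxide should not react with MeLi at −78 °C.

Step 15
Reactants: 21 bis(2,2,2-trifluoroethyl)phosphonoacetic acid; 22 2-(trimethylsilyl)ethanol
Product: 23 2-(trimethylsilyl)ethyl bis(2,2,2-trifluoroethyl)phosphonoacetate
Conditions: DCC, DMAP (cat.), CH2Cl2, 0 °C → rt
Reagents that add atoms: none
Why: Steglich esterification gives a Still–Gennari reagent whose ester can be cleaved by fluoride.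

Step 16
Reactants: 20 cis-15,5′-epoxy methyl ketone; 23 2-(trimethylsilyl)ethyl bis(2,2,2-trifluoroethyl)phosphonoacetate
Product: 25 target butenolide CNP0221530.1, via Z-epoxy enoate 24 (not isolated)
Conditions: (i) 23, KN(SiMe3)2, 18-crown-6, THF, −78 → −40 °C; (ii) Bu4NF, AcOH, THF, 0 °C → rt
Reagents that add atoms: none
Why: The potassium anion of 23 adds to the methyl ketone and eliminates rapidly (Still–Gennari olefination), which should place the ester cis to the oxygen-bearing C5′ and so forms C3′=C4′ with Z geometry (24). Fluoride then cleaves the trimethylsilylethyl ester, and the free carboxylate attacks C5′ anti to the epoxide C–O bond (5-exo-tet, SN2), forming O1′–C5′ and releasing the C15 alkoxide, which acetic acid protonates. The closest known reaction types are Z-selective Still–Gennari olefination of α-oxygenated methyl ketones followed by lactonisation, and cyclisation of γ,δ-epoxy acids to hydroxy-γ-lactones. The new C5′ stereocentre (S) is fixed by inversion of the (5′R) epoxide carbon of 24, and C15 (S) keeps its C–O bond and configuration. The step needs Z-selectivity (secured by the reagent and the α-oxygenated ketone; the E isomer cannot lactonise and is separable) and 5-exo over 6-endo opening at allylic C15 (secured by the cis-carboxylate geometry and the absence of strong acid). The same buffered fluoride removes both triethylsilyl ethers, so the step ends at the target.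

**Compound list**
1 | (+)-larixol, (13S)-labda-8(17),14-diene-6α,13-diol | C=C1C[C@H](O)[C@H]2C(C)(C)CCC[C@]2(C)[C@H]1CC[C@](C)(O)C=C | starting material
2 | 6α-hydroxy-14,15-dinorlabd-8(17)-en-13-one | C=C1C[C@H](O)[C@H]2C(C)(C)CCC[C@]2(C)[C@H]1CCC(C)=O | intermediate
3 | 13,13-ethylenedioxy-14,15-dinorlabd-8(17)-en-6α-ol | C=C1C[C@H](O)[C@H]2C(C)(C)CCC[C@]2(C)[C@H]1CCC3(C)OCCO3 | intermediate
4 | 8α,17-epoxy-13,13-ethylenedioxy-14,15-dinorlabdan-6α-ol | C1O[C@@]13C[C@H](O)[C@H]2C(C)(C)CCC[C@]2(C)[C@H]3CCC4(C)OCCO4 | intermediate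
5 | 6α-O-diethylhydrosilyl ether of 4 | C1O[C@@]13C[C@H](O[SiH](CC)CC)[C@H]2C(C)(C)CCC[C@]2(C)[C@H]3CCC4(C)OCCO4 | intermediate
6 | oxasilinane (6α-O–SiEt2–C18 bridge; 4α-CH2Si, 4β-CH3) | C1O[C@@]13C[C@H](O[Si](CC)(CC)C4)[C@H]2[C@@]4(C)CCC[C@]2(C)[C@H]3CCC5(C)OCCO5 | intermediate
7 | 8α,17-epoxy-13,13-ethylenedioxy-14,15-dinorlabdane-6α,18-diol | C1O[C@@]13C[C@H](O)[C@H]2[C@](C)(CO)CCC[C@]2(C)[C@H]3CCC4(C)OCCO4 | intermediate
8 | 17-iodo-13,13-ethylenedioxy-14,15-dinorlabdane-6α,8α,18-triol (iodohydrin) | IC[C@@]1(O)C[C@H](O)[C@H]2[C@](C)(CO)CCC[C@]2(C)[C@H]1CCC3(C)OCCO3 | intermediate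
9 | 13,13-ethylenedioxy-14,15-dinorlabd-8(17)-ene-6α,18-diol | C=C1C[C@H](O)[C@H]2[C@](C)(CO)CCC[C@]2(C)[C@H]1CCC3(C)OCCO3 | intermediate
10 | 6α,18-dihydroxy-14,15-dinorlabd-8(17)-en-13-one | C=C1C[C@H](O)[C@H]2[C@](C)(CO)CCC[C@]2(C)[C@H]1CCC(C)=O | intermediate
11 | 6α,18-bis(triethylsilyloxy)-14,15-dinorlabd-8(17)-en-13-one | C=C1C[C@H](O[Si](CC)(CC)CC)[C@H]2[C@](C)(CO[Si](CC)(CC)CC)CCC[C@]2(C)[C@H]1CCC(C)=O | intermediate
12 | (13E)-N-methoxy-N-methyl-6α,18-bis(triethylsilyloxy)labda-8(17),13-dien-15-amide | C=C1C[C@H](O[Si](CC)(CC)CC)[C@H]2[C@](C)(CO[Si](CC)(CC)CC)CCC[C@]2(C)[C@H]1CC/C(C)=C/C(=O)N(C)OC | intermediate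
13 | (13E)-6α,18-bis(triethylsilyloxy)labda-8(17),13-dien-15-al | C=C1C[C@H](O[Si](CC)(CC)CC)[C@H]2[C@](C)(CO[Si](CC)(CC)CC)CCC[C@]2(C)[C@H]1CC/C(C)=C/C=O | intermediate
14 | (R)-4-benzyloxazolidin-2-one | O=C1N[C@H](Cc2ccccc2)CO1 | starting material
15 | chloroacetyl chloride | ClCC(Cl)=O | starting material
16 | (R)-4-benzyl-3-(chloroacetyl)oxazolidin-2-one | ClCC(=O)N1[C@H](Cc2ccccc2)COC1=O | intermediate
17 | syn-chlorohydrin imide (15S,5′R) | C=C1C[C@H](O[Si](CC)(CC)CC)[C@H]2[C@](C)(CO[Si](CC)(CC)CC)CCC[C@]2(C)[C@H]1CC/C(C)=C/[C@H](O)[C@@H](Cl)C(=O)N1[C@H](Cc2ccccc2)COC1=O | intermediate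
18 | syn-chlorohydrin Weinreb amide (15S,5′R) | C=C1C[C@H](O[Si](CC)(CC)CC)[C@H]2[C@](C)(CO[Si](CC)(CC)CC)CCC[C@]2(C)[C@H]1CC/C(C)=C/[C@H](O)[C@@H](Cl)C(=O)N(C)OC | intermediate
19 | cis-15,5′-epoxy Weinreb amide (15S,5′S) | C=C1C[C@H](O[Si](CC)(CC)CC)[C@H]2[C@](C)(CO[Si](CC)(CC)CC)CCC[C@]2(C)[C@H]1CC/C(C)=C/[C@@H]1O[C@@H]1C(=O)N(C)OC | intermediate
20 | cis-15,5′-epoxy methyl ketone (15S,5′S) | C=C1C[C@H](O[Si](CC)(CC)CC)[C@H]2[C@](C)(CO[Si](CC)(CC)CC)CCC[C@]2(C)[C@H]1CC/C(C)=C/[C@@H]1O[C@@H]1C(C)=O | intermediate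
21 | bis(2,2,2-trifluoroethyl)phosphonoacetic acid | OC(=O)CP(=O)(OCC(F)(F)F)OCC(F)(F)F | starting material
22 | 2-(trimethylsilyl)ethanol | C[Si](C)(C)CCO | starting material
23 | 2-(trimethylsilyl)ethyl bis(2,2,2-trifluoroethyl)phosphonoacetate | C[Si](C)(C)CCOC(=O)CP(=O)(OCC(F)(F)F)OCC(F)(F)F | intermediate
24 | 2-(trimethylsilyl)ethyl (Z)-enoate of the cis-epoxide (3′Z; 15S,5′R) | C=C1C[C@H](O[Si](CC)(CC)CC)[C@H]2[C@](C)(CO[Si](CC)(CC)CC)CCC[C@]2(C)[C@H]1CC/C(C)=C/[C@@H]1O[C@@H]1/C(C)=C\C(=O)OCC[Si](C)(C)C | intermediate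
25 | CNP0221530.1 (15S,5′S) | C=C1C[C@H](O)[C@H]2[C@](C)(CO)CCC[C@]2(C)[C@H]1CC/C(C)=C/[C@H](O)[C@H]1OC(=O)C=C1C | target

**Step count and risks**
Total step count: 16. Longest linear sequence: 14 (steps 1–9, 11–14, 16).

Three steps most likely to fail:

1. Step 16. Z-selectivity in the olefination of the hindered epoxy ketone may be incomplete, and the carboxylate may open the epoxide in the 6-endo mode at allylic C15 or the product may translactonise under base. The fallback builds the C15–C5′ bond instead and sets out from enal 13. Commercial 4-methylfuran-2(5H)-one is silylated (t-BuMe2SiOSO2CF3, Et3N, CH2Cl2) to 2-(tert-butyldimethylsilyloxy)-4-methylfuran F1. A vinylogous Mukaiyama aldol addition of F1 to 13 under Ti(Oi-Pr)4/BINOL catalysis (Lewis-acid additions of 2-silyloxyfurans are threo-selective; the BINOL antipode that gives 15S,5′S is to be fixed in a model reaction) gives the bis(triethylsilyl) butenolide F2. Bu4NF/AcOH then desilylates F2, and the route is rejoined at 25.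

2. Step 4. The spiro-epoxide may be opened or reduced under the rhodium hydride/silane conditions, or the six-membered C–H silylation may not proceed. The fallback uses alkoxy-radical 1,5-hydrogen transfer (Barton nitrite photolysis) and sets out from 4. NOCl/pyridine gives the 6α-nitrite F3. Irradiation (350 nm, toluene) followed by thermal isomerisation of the C18 nitroso compound gives the 18-oxime F4. Aqueous NaHSO3/EtOH releases the aldehyde as the 6α,18-lactol F5, and NaBH4 in MeOH reduces F5 to the diol, rejoining the route at 7.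

3. Step 8. The ketone olefination may give poor E/Z control at C13=C14, with a difficult separation. The fallback uses stereospecific alkyne carbometalation and sets out from 11. LiN(i-Pr)2, then ClP(O)(OEt)2, then excess LiN(i-Pr)2 converts the methyl ketone into the terminal alkyne F6. Zirconium-catalysed Negishi carboalumination (Me3Al, Cp2ZrCl2, CH2Cl2), then n-BuLi and (CH2O)n, gives the (13E)-allylic alcohol F7 by syn addition. MnO2 in CH2Cl2 oxidises F7 to the enal, rejoining the route at 13.

**Further compounds**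
F1 | step 16 | 2-(tert-butyldimethylsilyloxy)-4-methylfuran | CC1=COC(O[Si](C)(C)C(C)(C)C)=C1
F2 | step 16 | 6α,18-bis(triethylsilyl) ether of the target | C=C1C[C@H](O[Si](CC)(CC)CC)[C@H]2[C@](C)(CO[Si](CC)(CC)CC)CCC[C@]2(C)[C@H]1CC/C(C)=C/[C@H](O)[C@H]1OC(=O)C=C1C
F3 | step 4 | 6α-nitrite ester of 4 | C1O[C@@]13C[C@H](ON=O)[C@H]2C(C)(C)CCC[C@]2(C)[C@H]3CCC4(C)OCCO4
F4 | step 4 | 8α,17-epoxy-13,13-ethylenedioxy-6α-hydroxy-14,15-dinorlabdan-18-al oxime | C1O[C@@]13C[C@H](O)[C@H]2[C@](C)(C=NO)CCC[C@]2(C)[C@H]3CCC4(C)OCCO4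
F5 | step 4 | 6α,18-epoxy-18-hydroxy lactol of the 8α,17-epoxy ketal | C1O[C@@]13C[C@H](OC4O)[C@H]2[C@@]4(C)CCC[C@]2(C)[C@H]3CCC5(C)OCCO5
F6 | step 8 | 6α,18-bis(triethylsilyloxy)-15,16-dinorlabd-8(17)-en-13-yne (terminal alkyne) | C=C1C[C@H](O[Si](CC)(CC)CC)[C@H]2[C@](C)(CO[Si](CC)(CC)CC)CCC[C@]2(C)[C@H]1CCC#C
F7 | step 8 | (13E)-6α,18-bis(triethylsilyloxy)labda-8(17),13-dien-15-ol | C=C1C[C@H](O[Si](CC)(CC)CC)[C@H]2[C@](C)(CO[Si](CC)(CC)CC)CCC[C@]2(C)[C@H]1CC/C(C)=C/CO
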